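## Retrosynthetic overview

1. Target 13 ⇒ hydroperoxide 12: the only ring, the 1,2-dioxolane, is closed last by 5-exo conjugate addition of the C5 hydroperoxide to its own (E)-enoate (O–C3 bond), with a chiral base fixing C3.
2. 12 ⇒ skipped dienoate 10 + O2: the tertiary C5–OO bond comes from cobalt-hydride hydrogen-atom transfer to the 1,1-disubstituted alkene.
3. 10 ⇒ alkenylzinc 9 + bromo-enoate 7 (Negishi allyl–alkenyl coupling, C4–C5 bond); 9 comes from methyl ketone 5 by a Shapiro reaction.
4. 5 ⇒ bromide 1 + enone 2: copper-catalysed asymmetric conjugate addition makes the C7–C8 bond and sets C7.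

Assumption: the sense of induction of the ligand in step 1 is assigned by analogy with the closest precedents; if the first run shows the opposite sense, the mirror-image ligand is used and nothing else changes. For the organocatalyst in step 5, the first run settles the choice of enantiomer.

Numbering used below: C1 is the ester carbon, C3 and C5 are the ring carbons, C7 is the side-chain CH(CH3). The target is (3R,5S,7R), with the two ring methyl groups trans.

## Route

**Step 1**
Reactants: 1 (6-bromohexyl)benzene; 2 (E)-pent-3-en-2-one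
Product: 5 (R)-4-methyl-10-phenyldecan-2-one, via Grignard reagent 3 (not isolated), via magnesium enolate 4 (not isolated)
Conditions: Mg, Et2O, reflux; then CuBr·SMe2 (5 mol %), (S,R)-Josiphos [(S)-1-[(R)-2-(diphenylphosphino)ferrocenyl]ethyldicyclohexylphosphine] (6 mol %), t-BuOMe, −75 °C, 2 added over 2 h; 1 M HCl
Reagents that add atoms: none
Why: Copper/Josiphos-catalysed asymmetric conjugate addition of a Grignard reagent to an acyclic enone; the chiral copper complex delivers the 6-phenylhexyl group to one face of the β-carbon and so sets C7 as R (expected about 90–95 % ee).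

**Step 2**
Reactants: 5 (R)-4-methyl-10-phenyldecan-2-one
Product: 6 N'-[(2E,4R)-4-methyl-10-phenyldecan-2-ylidene]-2,4,6-tri(propan-2-yl)benzenesulfonohydrazide
Conditions: 2,4,6-tri(propan-2-yl)benzenesulfonohydrazide (1.05 equiv), cat. HCl, THF, rt
Reagents that add atoms: 2,4,6-tri(propan-2-yl)benzenesulfonohydrazide, CC(C)c1cc(C(C)C)c(S(=O)(=O)NN)c(C(C)C)c1
Why: Acid-catalysed hydrazone condensation gives the (E)-arenesulfonylhydrazone needed for a regioselective Shapiro reaction; the C7 centre is β to the carbonyl, not enolisable, and is untouched.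

**Step 3**
Reactants: 6 N'-[(2E,4R)-4-methyl-10-phenyldecan-2-ylidene]-2,4,6-tri(propan-2-yl)benzenesulfonohydrazide; 7 methyl (E)-4-bromo-3-methylbut-2-enoate
Product: 10 methyl (2E,7R)-3,7-dimethyl-5-methylidene-13-phenyltridec-2-enoate, via alkenyllithium 8 (not isolated), via alkenylzinc bromide 9 (not isolated)
Conditions: n-BuLi (2.1 equiv), TMEDA/hexane, −78 → 0 °C; ZnBr2 (1.2 equiv), THF, −78 → 0 °C; 7 (1.2 equiv), Pd(PPh3)4 (5 mol %), 0 °C → rt
Reagents that add atoms: none
Why: Shapiro reaction (dianion formed at the methyl group, loss of sulfinate and N2) gives the 2-lithio-1-alkene, which after lithium-to-zinc exchange undergoes Negishi allyl–alkenyl coupling at the less hindered terminus of the π-allylpalladium intermediate, keeping the E-enoate; no stereocentre is formed. Any Z-isomer is removed on silica.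

**Step 4**
Reactants: 10 methyl (2E,7R)-3,7-dimethyl-5-methylidene-13-phenyltridec-2-enoate
Product: 12 methyl (2E,7R)-5-hydroperoxy-3,5,7-trimethyl-13-phenyltridec-2-enoate (1:1 at C5), via silyl peroxide 11 (not isolated)
Conditions: Co(thd)2 (10 mol %; thd = 2,2,6,6-tetramethylheptane-3,5-dionate), O2 (1 atm), Et3SiH (2 equiv), ClCH2CH2Cl, rt; then cat. HCl, MeOH, 0 °C
Reagents that add atoms: dioxygen, O=O
Why: Mukaiyama–Isayama hydroperoxysilylation: a cobalt hydride transfers a hydrogen atom to the electron-rich 1,1-disubstituted alkene, the tertiary C5 radical traps O2, and the electron-poor enoate is untouched; C5 is formed without control (about 1:1), and acidic methanolysis frees the hydroperoxide without starting the base-dependent ring closure.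

**Step 5**
Reactants: 12 methyl (2E,7R)-5-hydroperoxy-3,5,7-trimethyl-13-phenyltridec-2-enoate (1:1 at C5)
Product: 13 methyl 2-[(3R,5S)-3,5-dimethyl-5-[(2R)-2-methyl-8-phenyloctyl]-1,2-dioxolan-3-yl]acetate
Conditions: bifunctional iminophosphorane catalyst (10 mol %; tris(4-methoxyphenyl)iminophosphorane of the tert-leucine-derived 3,5-bis(trifluoromethyl)phenyl thiourea, the enantiomer that gives 3R), toluene, −20 °C → rt; then SiO2 chromatography to remove the cis-(3R,5R) isomer
Reagents that add atoms: none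
Why: Proposed new method: the superbasic iminophosphorane deprotonates the hydroperoxide, the thiourea binds the ester carbonyl, and the tight chiral ion pair directs 5-exo peroxy-Michael attack to one face of the (E)-β-methyl enoate, so C3 is set as R in both C5 epimers; the (5S) half gives the trans target and the (5R) half gives the cis-(3R,5R) ring diastereomer, separable on silica (ceiling 50 %); closest known reaction types are the iminophosphorane-catalysed enantioselective intramolecular oxa-Michael addition of alcohols to α,β-unsaturated esters and the amine-mediated racemic cyclisation of δ-hydroperoxy enoates to 1,2-dioxolanes.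

## Compound list

1 | (6-bromohexyl)benzene | BrCCCCCCc1ccccc1 | starting material
2 | (E)-pent-3-en-2-one | C/C=C/C(C)=O | starting material
3 | (6-phenylhexyl)magnesium bromide | Br[Mg]CCCCCCc1ccccc1 | intermediate
4 | bromomagnesium (4R)-4-methyl-10-phenyldec-2-en-2-olate (enolate geometry not defined) | CC(O[Mg]Br)=C[C@H](C)CCCCCCc1ccccc1 | intermediate
5 | (R)-4-methyl-10-phenyldecan-2-one | CC(=O)C[C@H](C)CCCCCCc1ccccc1 | intermediate
6 | N'-[(2E,4R)-4-methyl-10-phenyldecan-2-ylidene]-2,4,6-tri(propan-2-yl)benzenesulfonohydrazide | C/C(C[C@H](C)CCCCCCc1ccccc1)=N\NS(=O)(=O)c1c(C(C)C)cc(C(C)C)cc1C(C)C | intermediate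
7 | methyl (E)-4-bromo-3-methylbut-2-enoate | COC(=O)/C=C(\C)CBr | starting material
8 | [(4R)-4-methyl-10-phenyldec-1-en-2-yl]lithium | [Li]C(=C)C[C@H](C)CCCCCCc1ccccc1 | intermediate
9 | bromo[(4R)-4-methyl-10-phenyldec-1-en-2-yl]zinc | Br[Zn]C(=C)C[C@H](C)CCCCCCc1ccccc1 | intermediate
10 | methyl (2E,7R)-3,7-dimethyl-5-methylidene-13-phenyltridec-2-enoate | COC(=O)/C=C(\C)CC(=C)C[C@H](C)CCCCCCc1ccccc1 | intermediate
11 | methyl (2E,7R)-3,5,7-trimethyl-13-phenyl-5-[(triethylsilyl)peroxy]tridec-2-enoate (1:1 at C5) | COC(=O)/C=C(\C)CC(C)(OO[Si](CC)(CC)CC)C[C@H](C)CCCCCCc1ccccc1 | intermediate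
12 | methyl (2E,7R)-5-hydroperoxy-3,5,7-trimethyl-13-phenyltridec-2-enoate (1:1 at C5) | COC(=O)/C=C(\C)CC(C)(OO)C[C@H](C)CCCCCCc1ccccc1 | intermediate
13 | methyl 2-[(3R,5S)-3,5-dimethyl-5-[(2R)-2-methyl-8-phenyloctyl]-1,2-dioxolan-3-yl]acetate | COC(=O)C[C@@]1(C)C[C@](C)(C[C@H](C)CCCCCCc2ccccc2)OO1 | target

## Step count and risks

Total step count: 5. Longest linear sequence: 5 steps (from 1).

Stereocentres: C7 is set in step 1 and never becomes enolisable. C5 is formed in step 4 as a 1:1 pair, and the 5S series is selected in step 5 when the cis isomer is removed. C3 is set in step 5 by the catalyst.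

The three steps most likely to fail:

**Step 5 (catalyst control at C3 on a plain methyl ester).** If selectivity is low, the (3S,5R,7R) trans isomer forms and cannot be separated from the target on silica. The fallback sets out from 10 and comes back at 13, replacing the ester by a two-point-binding acceptor for hydrogen-bond catalysis.
- LiOH in THF/MeOH/H2O gives (2E,7R)-3,7-dimethyl-5-methylidene-13-phenyltridec-2-enoic acid F1.
- 3,5-Dimethylpyrazole, EDC·HCl and DMAP give (2E,7R)-1-(3,5-dimethyl-1H-pyrazol-1-yl)-3,7-dimethyl-5-methylidene-13-phenyltridec-2-en-1-one F2.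
- Co(thd)2, O2 and Et3SiH give (2E,7R)-1-(3,5-dimethyl-1H-pyrazol-1-yl)-3,5,7-trimethyl-13-phenyl-5-[(triethylsilyl)peroxy]tridec-2-en-1-one F3.
- Buffered HF·pyridine at −20 °C frees (2E,7R)-1-(3,5-dimethyl-1H-pyrazol-1-yl)-5-hydroperoxy-3,5,7-trimethyl-13-phenyltridec-2-en-1-one F4 in the presence of a quinidine- or quinine-derived 3,5-bis(trifluoromethyl)benzyl squaramide (10 mol %, toluene; the pseudoenantiomer that delivers 3R on ring closure).
- The squaramide closes F4 to 1-(3,5-dimethyl-1H-pyrazol-1-yl)-2-[(3R,5S)-3,5-dimethyl-5-[(2R)-2-methyl-8-phenyloctyl]-1,2-dioxolan-3-yl]ethan-1-one F5, which is separated from its cis isomer.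
- MeOH with cat. DMAP converts F5 into 13.

**Step 3 (Shapiro/Negishi in one flask).** The risks are protonation of 8, capture of the π-allyl by sulfinate, and E/Z leakage. The fallback sets out from 5 and comes back at 10.
- KHMDS at −78 °C then PhNTf2 gives the kinetic enol triflate (4R)-4-methyl-10-phenyldec-1-en-2-yl trifluoromethanesulfonate F6.
- Me3SnSnMe3, Pd(PPh3)4 and LiCl give trimethyl[(4R)-4-methyl-10-phenyldec-1-en-2-yl]stannane F7.
- Stille coupling of F7 with 7 (Pd2(dba)3, tri(2-furyl)phosphine, THF, 50 °C) gives 10.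

**Step 1 (enantioselectivity, sense of induction and 1,4- versus 1,2-addition with a small enone).** The fallback sets out from Grignard reagent 3 and comes back at 5, replacing catalyst control by a stereospecific chiral-pool substitution.
- CuBr·SMe2-catalysed SN2 opening of (R)-4-methyloxetan-2-one (C[C@@H]1CC(=O)O1) at the secondary carbon, with inversion, gives (3R)-3-methyl-9-phenylnonanoic acid F8.
- MeLi (2.2 equiv, Et2O, 0 °C, acidic quench) converts F8 into 5.

## Further compounds

F1 | step 5 | (2E,7R)-3,7-dimethyl-5-methylidene-13-phenyltridec-2-enoic acid | OC(=O)/C=C(\C)CC(=C)C[C@H](C)CCCCCCc1ccccc1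
F2 | step 5 | (2E,7R)-1-(3,5-dimethyl-1H-pyrazol-1-yl)-3,7-dimethyl-5-methylidene-13-phenyltridec-2-en-1-one | Cc1cc(C)n(n1)C(=O)/C=C(\C)CC(=C)C[C@H](C)CCCCCCc1ccccc1
F3 | step 5 | (2E,7R)-1-(3,5-dimethyl-1H-pyrazol-1-yl)-3,5,7-trimethyl-13-phenyl-5-[(triethylsilyl)peroxy]tridec-2-en-1-one (1:1 at C5) | Cc1cc(C)n(n1)C(=O)/C=C(\C)CC(C)(OO[Si](CC)(CC)CC)C[C@H](C)CCCCCCc1ccccc1
F4 | step 5 | (2E,7R)-1-(3,5-dimethyl-1H-pyrazol-1-yl)-5-hydroperoxy-3,5,7-trimethyl-13-phenyltridec-2-en-1-one (1:1 at C5) | Cc1cc(C)n(n1)C(=O)/C=C(\C)CC(C)(OO)C[C@H](C)CCCCCCc1ccccc1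
F5 | step 5 | 1-(3,5-dimethyl-1H-pyrazol-1-yl)-2-[(3R,5S)-3,5-dimethyl-5-[(2R)-2-methyl-8-phenyloctyl]-1,2-dioxolan-3-yl]ethan-1-one | Cc1cc(C)n(n1)C(=O)C[C@@]1(C)C[C@](C)(C[C@H](C)CCCCCCc2ccccc2)OO1
F6 | step 3 | (4R)-4-methyl-10-phenyldec-1-en-2-yl trifluoromethanesulfonate | C=C(OS(=O)(=O)C(F)(F)F)C[C@H](C)CCCCCCc1ccccc1
F7 | step 3 | trimethyl[(4R)-4-methyl-10-phenyldec-1-en-2-yl]stannane | C=C([Sn](C)(C)C)C[C@H](C)CCCCCCc1ccccc1
F8 | step 1 | (3R)-3-methyl-9-phenylnonanoic acid | OC(=O)C[C@H](C)CCCCCCc1ccccc1
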